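**Retrosynthetic overview**
1. The pyranone ring (ring C) is the only ring built and is closed last: O1–C2 bond formation from a 2'-hydroxy β-keto acetal with loss of two MeOH.
2. The acetal comes from a 2'-O-benzyl chalcone by a Tl(III)-mediated oxidative 1,2-aryl shift, which moves the trimethoxyphenyl ring onto the future C3.
3. The chalcone comes from a Claisen–Schmidt aldol condensation of an A-ring acetophenone with 3,4,5-trimethoxybenzaldehyde; this C–C bond becomes C2–C3 and joins the two halves.
4. The acetophenone comes from methoxyhydroquinone (acetylation para to OMe, then bis-benzylation), which comes from vanillin by Dakin oxidation.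
5. Rings A and B are bought as aromatic rings.

Assumption: the target has no stereocentre and no stereogenic double bond, so it is achiral and no enantiocontrol is needed; the stereocentres in intermediates 7, 9, 10, 11 and 12 are racemic and are erased before the end.

**Step 1**
Reactants: 1 vanillin (4-hydroxy-3-methoxybenzaldehyde)
Product: 3 2-methoxybenzene-1,4-diol (methoxyhydroquinone), via 4-hydroxy-3-methoxyphenyl formate 2 (not isolated)
Conditions: 30% aq H2O2 (1.2 equiv), NaOH (2 equiv), H2O, 0 °C to rt, N2; then aq HCl to pH 2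
Reagents that add atoms: hydrogen peroxide, OO
Why: Dakin oxidation, in which hydroperoxide adds to the aldehyde of the p-hydroxybenzaldehyde, the electron-rich aryl group migrates to oxygen and the aryl formate 2 is saponified in the flask; no stereocentre is formed.

**Step 2**
Reactants: 3 2-methoxybenzene-1,4-diol
Product: 4 1-(2,5-dihydroxy-4-methoxyphenyl)ethan-1-one
Conditions: AcOH (1.5 equiv), BF3·OEt2 (4 equiv), 90 °C, 2 h, N2; then aq NaOAc
Reagents that add atoms: acetic acid, CC(=O)O
Why: BF3-mediated Friedel–Crafts (Fries-type) C-acetylation goes to the one unhindered position that is para to OMe and ortho to OH, and the product is held as the chelated o-hydroxy ketone; no stereocentre is formed.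

**Step 3**
Reactants: 4 1-(2,5-dihydroxy-4-methoxyphenyl)ethan-1-one
Product: 5 1-[2,5-bis(benzyloxy)-4-methoxyphenyl]ethan-1-one
Conditions: BnBr (2.5 equiv), K2CO3 (4 equiv), KI (cat.), DMF, 70 °C, N2
Reagents that add atoms: benzyl bromide, BrCc1ccccc1
Why: Williamson ether synthesis with excess benzyl bromide in hot DMF alkylates both the free 5-OH and the hydrogen-bonded 2-OH, so the later rearrangement cannot divert to an aurone; no stereocentre is formed.

**Step 4**
Reactants: 5 1-[2,5-bis(benzyloxy)-4-methoxyphenyl]ethan-1-one; 6 3,4,5-trimethoxybenzaldehyde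
Product: 8 (E)-1-[2,5-bis(benzyloxy)-4-methoxyphenyl]-3-(3,4,5-trimethoxyphenyl)prop-2-en-1-one, via aldol adduct 7 (not isolated)
Conditions: KOH (50% aq, 3 equiv), EtOH/THF, rt, 24 h
Reagents that add atoms: none
Why: Claisen–Schmidt crossed aldol condensation, in which only ketone 5 can enolise and only aldehyde 6 is the electrophile, and E1cB dehydration of the racemic aldol 7 removes its carbinol stereocentre and gives the thermodynamic E-enone.

**Step 5**
Reactants: 8 (E)-1-[2,5-bis(benzyloxy)-4-methoxyphenyl]-3-(3,4,5-trimethoxyphenyl)prop-2-en-1-one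
Product: 10 rac-1-[2,5-bis(benzyloxy)-4-methoxyphenyl]-3,3-dimethoxy-2-(3,4,5-trimethoxyphenyl)propan-1-one, via methoxythallation adduct 9 (not isolated)
Conditions: Tl(NO3)3·3H2O (1.1 equiv), MeOH/CH2Cl2 3:1, rt, 4 h; filter off TlNO3
Reagents that add atoms: methanol, CO; thallium(III) nitrate, [Tl+3].[O-][N+](=O)[O-].[O-][N+](=O)[O-].[O-][N+](=O)[O-] (its atoms stay only in 9, none in 10)
Why: Thallium(III)-mediated oxidative 1,2-aryl rearrangement of a chalcone, in which methoxythallation gives 9, the trimethoxyphenyl group shifts from Cβ to Cα as Tl(I) leaves and the oxocarbenium ion is trapped by methanol; the new C2 stereocentre is formed racemic and is removed in step 6.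

**Step 6**
Reactants: 10 rac-1-[2,5-bis(benzyloxy)-4-methoxyphenyl]-3,3-dimethoxy-2-(3,4,5-trimethoxyphenyl)propan-1-one
Product: 13 6-hydroxy-7-methoxy-3-(3,4,5-trimethoxyphenyl)-4H-chromen-4-one, via dihydroxy acetal 11 (not isolated), via 2-methoxyisoflavanone 12 (not isolated)
Conditions: H2 (1 atm), 10% Pd/C, EtOAc/MeOH, rt; filter under N2; then 10% HCl in MeOH, reflux, 2 h
Reagents that add atoms: none
Why: Hydrogenolysis of both benzyl ethers gives 11, whose 2'-OH closes onto the acid-ionised acetal (transacetalisation) to give 12, and β-elimination of methanol forms the conjugated 4-pyranone and destroys the racemic stereocentres.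

**Compound list**
1 | vanillin (4-hydroxy-3-methoxybenzaldehyde) | COc1cc(C=O)ccc1O | starting material
2 | 4-hydroxy-3-methoxyphenyl formate | COc1cc(OC=O)ccc1O | intermediate
3 | 2-methoxybenzene-1,4-diol | COc1cc(O)ccc1O | intermediate
4 | 1-(2,5-dihydroxy-4-methoxyphenyl)ethan-1-one | CC(=O)c1cc(O)c(OC)cc1O | intermediate
5 | 1-[2,5-bis(benzyloxy)-4-methoxyphenyl]ethan-1-one | CC(=O)c1cc(OCc2ccccc2)c(OC)cc1OCc1ccccc1 | intermediate
6 | 3,4,5-trimethoxybenzaldehyde | COc1cc(C=O)cc(OC)c1OC | starting material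
7 | rac-1-[2,5-bis(benzyloxy)-4-methoxyphenyl]-3-hydroxy-3-(3,4,5-trimethoxyphenyl)propan-1-one (racemic) | COc1cc(C(O)CC(=O)c2cc(OCc3ccccc3)c(OC)cc2OCc2ccccc2)cc(OC)c1OC | intermediate
8 | (E)-1-[2,5-bis(benzyloxy)-4-methoxyphenyl]-3-(3,4,5-trimethoxyphenyl)prop-2-en-1-one | COc1cc(/C=C/C(=O)c2cc(OCc3ccccc3)c(OC)cc2OCc2ccccc2)cc(OC)c1OC | intermediate
9 | 1-[2,5-bis(benzyloxy)-4-methoxyphenyl]-2-(dinitratothallio)-3-methoxy-3-(3,4,5-trimethoxyphenyl)propan-1-one (racemic, transient) | COc1cc(C(OC)C([Tl](O[N+](=O)[O-])O[N+](=O)[O-])C(=O)c2cc(OCc3ccccc3)c(OC)cc2OCc2ccccc2)cc(OC)c1OC | intermediate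
10 | rac-1-[2,5-bis(benzyloxy)-4-methoxyphenyl]-3,3-dimethoxy-2-(3,4,5-trimethoxyphenyl)propan-1-one (racemic) | COc1cc(C(C(OC)OC)C(=O)c2cc(OCc3ccccc3)c(OC)cc2OCc2ccccc2)cc(OC)c1OC | intermediate
11 | rac-1-(2,5-dihydroxy-4-methoxyphenyl)-3,3-dimethoxy-2-(3,4,5-trimethoxyphenyl)propan-1-one (racemic) | COc1cc(C(C(OC)OC)C(=O)c2cc(O)c(OC)cc2O)cc(OC)c1OC | intermediate
12 | 6-hydroxy-2,7-dimethoxy-3-(3,4,5-trimethoxyphenyl)chroman-4-one (racemic mixture of diastereomers) | COc1cc2OC(OC)C(c3cc(OC)c(OC)c(OC)c3)C(=O)c2cc1O | intermediate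
13 | 6-hydroxy-7-methoxy-3-(3,4,5-trimethoxyphenyl)-4H-chromen-4-one (achiral) | COc1cc2occ(-c3cc(OC)c(OC)c(OC)c3)c(=O)c2cc1O | target

**Totals**
Total step count: 6. Longest linear sequence: 6 steps (1 → 3 → 4 → 5 → 8 → 10 → 13); aldehyde 6 is bought.

**Three steps most likely to fail**

Step 5 (oxidative aryl shift). The 3,4,5-trimethoxyphenyl ring is only a moderate migrating group, the A ring is very electron-rich, and Tl(III) can over-oxidise. The fallback sets out from 8 and comes back to the route at 13. Weitz–Scheffer epoxidation of 8 (30% H2O2, aq NaOH, MeOH/THF, 0 °C to rt) gives the racemic trans-epoxide [2,5-bis(benzyloxy)-4-methoxyphenyl][3-(3,4,5-trimethoxyphenyl)oxiran-2-yl]methanone F1. BF3·OEt2 in CH2Cl2 at 0 °C opens it at the benzylic carbon and a Meinwald-type 1,2-aroyl shift gives 3-[2,5-bis(benzyloxy)-4-methoxyphenyl]-3-oxo-2-(3,4,5-trimethoxyphenyl)propanal F2. Hydrogenolysis (H2, Pd/C) removes both benzyl groups and the freed 2'-OH closes onto the aldehyde to give 2,6-dihydroxy-7-methoxy-3-(3,4,5-trimethoxyphenyl)chroman-4-one F3, which loses water with catalytic HCl in MeOH to give 13.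

Step 2 (acetylation of the free hydroquinone). Risks are air oxidation of 3 or 4 to quinones, O-acetylation and incomplete regiocontrol. The fallback sets out from 3 and comes back to the route at 5, bypassing 4. Both hydroxyls of 3 are benzylated first (BnBr, K2CO3, DMF) to give 1,4-bis(benzyloxy)-2-methoxybenzene F4. This oxidation-stable triether is then acetylated by a conventional Friedel–Crafts reaction with acetyl chloride and SnCl4 in CH2Cl2 at −20 to 0 °C, which goes para to the methoxy group and gives 5 directly.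

Step 6 (hydrogenolysis then cyclisation). Risks are over-reduction of the aryl ketone, catalyst poisoning by traces of thallium, and air oxidation of the hydroquinone 11. The fallback sets out from 4 and comes back to the route at 13, replacing benzyl by acid-labile protection so that no hydrogenation is needed. Compound 4 is converted with MOMCl and i-Pr2NEt (NaH in DMF for the chelated OH) into 1-[4-methoxy-2,5-bis(methoxymethoxy)phenyl]ethan-1-one F5. Claisen–Schmidt condensation of F5 with 6 (KOH, EtOH) gives (E)-1-[4-methoxy-2,5-bis(methoxymethoxy)phenyl]-3-(3,4,5-trimethoxyphenyl)prop-2-en-1-one F6. Tl(NO3)3 in MeOH rearranges F6 to rac-3,3-dimethoxy-1-[4-methoxy-2,5-bis(methoxymethoxy)phenyl]-2-(3,4,5-trimethoxyphenyl)propan-1-one F7. A single treatment with 10% HCl in MeOH at reflux removes both MOM groups and closes the ring through 11 and 12 to give 13.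

**Further compounds**
F1 | step 5 | [2,5-bis(benzyloxy)-4-methoxyphenyl][3-(3,4,5-trimethoxyphenyl)oxiran-2-yl]methanone (racemic trans, one enantiomer drawn) | O=C(c1cc(OCc2ccccc2)c(OC)cc1OCc1ccccc1)[C@@H]1O[C@H]1c1cc(OC)c(OC)c(OC)c1
F2 | step 5 | 3-[2,5-bis(benzyloxy)-4-methoxyphenyl]-3-oxo-2-(3,4,5-trimethoxyphenyl)propanal (racemic, enolisable) | COc1cc(C(C=O)C(=O)c2cc(OCc3ccccc3)c(OC)cc2OCc2ccccc2)cc(OC)c1OC
F3 | step 5 | 2,6-dihydroxy-7-methoxy-3-(3,4,5-trimethoxyphenyl)chroman-4-one (racemic mixture of diastereomers) | COc1cc2OC(O)C(c3cc(OC)c(OC)c(OC)c3)C(=O)c2cc1O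
F4 | step 2 | 1,4-bis(benzyloxy)-2-methoxybenzene | COc1cc(OCc2ccccc2)ccc1OCc1ccccc1
F5 | step 6 | 1-[4-methoxy-2,5-bis(methoxymethoxy)phenyl]ethan-1-one | CC(=O)c1cc(OCOC)c(OC)cc1OCOC
F6 | step 6 | (E)-1-[4-methoxy-2,5-bis(methoxymethoxy)phenyl]-3-(3,4,5-trimethoxyphenyl)prop-2-en-1-one | COCOc1cc(OC)c(OCOC)cc1C(=O)/C=C/c1cc(OC)c(OC)c(OC)c1
F7 | step 6 | rac-3,3-dimethoxy-1-[4-methoxy-2,5-bis(methoxymethoxy)phenyl]-2-(3,4,5-trimethoxyphenyl)propan-1-one (racemic) | COCOc1cc(OC)c(OCOC)cc1C(=O)C(C(OC)OC)c1cc(OC)c(OC)c(OC)c1
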